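The target is cut at two adjacent ring-A bonds, O1–C8a and C4–C4a, and at O1–C2 of ring C. A fluoride-released 3,5-bis(MOM-oxy)benzyne is expected to insert into the C–O bond of an α-prenylcinnamic acid, and the resulting phenoxide to close the pyranone in the same flask, giving the protected 3-prenylflavanone in one operation. The step exploits the fact that C8a and C4a are neighbouring ring-A carbons and that the C5 oxygen flanks C4a, so a 3-alkoxyaryne places the acyl group beside it. Precursors: an ortho-silyl aryl triflate from phloroglucinol and a MOM-protected (E)-α-prenylcinnamic acid from 2-methoxyhydroquinone. DDQ dehydrogenation and acid unmasking finish the route.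

Key step: step 10

Remark: the target has no stereocentre; 14, 19 and F2 are racemates, each drawn as one enantiomer (19 as 2R,3S, the trans isomer).

Step 1
Reactants: 1 phloroglucinol
Product: 2 3,5-bis(methoxymethoxy)phenol
Conditions: MOMCl (2.0 equiv, slow addition), i-Pr2NEt (2.2 equiv), DMF, 0 °C to rt
Reagents that add atoms: chloromethyl methyl ether (MOMCl), COCCl
Why: Williamson-type O-alkylation of three equivalent phenols with an α-chloro ether should give mainly the bis-ether when two equivalents are dosed, and the mono- and tris-ethers are separable by chromatography.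

Step 2
Reactants: 2 3,5-bis(methoxymethoxy)phenol
Product: 3 2-bromo-3,5-bis(methoxymethoxy)phenol
Conditions: NBS (1.0 equiv), i-Pr2NH (10 mol %), CH2Cl2, −78 °C to 0 °C
Reagents that add atoms: N-bromosuccinimide (NBS), O=C1CCC(=O)N1Br
Why: Electrophilic aromatic bromination in which the secondary amine relays bromine as an N-bromoamine hydrogen-bonded to the phenol, so that one of the two equivalent ortho positions should be preferred over the crowded C4 between the two MOM ethers.

Step 3
Reactants: 3 2-bromo-3,5-bis(methoxymethoxy)phenol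
Product: 6 3,5-bis(methoxymethoxy)-2-(trimethylsilyl)phenyl trifluoromethanesulfonate, via aryl trimethylsilyl ether 4 (not isolated), via lithium ortho-silylphenoxide 5 (not isolated)
Conditions: HMDS, THF, 65 °C, then evaporate; n-BuLi, THF, −100 to −78 °C; Tf2O, −78 °C to rt
Reagents that add atoms: hexamethyldisilazane (HMDS), C[Si](C)(C)N[Si](C)(C)C; trifluoromethanesulfonic anhydride (Tf2O), O=S(=O)(OS(=O)(=O)C(F)(F)F)C(F)(F)F
Why: O-silylation, bromine–lithium exchange and 1,3-O→C silyl migration (retro-Brook rearrangement) should give the hindered phenoxide, which is triflated in the same flask; exchange at −100 °C is faster than MOM-directed deprotonation.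

Step 4
Reactants: 7 2-methoxyhydroquinone
Product: 8 2-methoxy-1,4-bis(methoxymethoxy)benzene
Conditions: MOMCl (2.5 equiv), i-Pr2NEt (3 equiv), DMF, 0 °C to rt, N2
Reagents that add atoms: chloromethyl methyl ether (MOMCl), COCCl
Why: Exhaustive Williamson-type etherification of both phenols; exclusion of air protects the electron-rich hydroquinone until it is capped.

Step 5
Reactants: 8 2-methoxy-1,4-bis(methoxymethoxy)benzene
Product: 9 1-bromo-4-methoxy-2,5-bis(methoxymethoxy)benzene
Conditions: NBS (1.05 equiv), MeCN, 0 °C to rt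
Reagents that add atoms: N-bromosuccinimide (NBS), O=C1CCC(=O)N1Br
Why: Electrophilic aromatic bromination of a 1,2,4-trioxygenated benzene should go to the only free position that is para to an oxygen (the OMe) and ortho to another, as it does for 1,2,4-trimethoxybenzene.

Step 6
Reactants: 9 1-bromo-4-methoxy-2,5-bis(methoxymethoxy)benzene
Product: 11 4-methoxy-2,5-bis(methoxymethoxy)benzaldehyde, via aryllithium 10 (not isolated)
Conditions: n-BuLi, THF, −78 °C; DMF, −78 to 0 °C; H2O
Reagents that add atoms: N,N-dimethylformamide (DMF), CN(C)C=O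
Why: Bromine–lithium exchange followed by formylation with DMF (Bouveault aldehyde synthesis) places the formyl group at the brominated carbon, independent of the directing power of the MOM ethers.

Step 7
Reactants: 12 triethyl phosphonoacetate; 13 prenyl bromide
Product: 14 ethyl 2-(diethoxyphosphoryl)-5-methylhex-4-enoate (racemic)
Conditions: NaH (1.0 equiv), THF, 0 °C; then 13 (0.9 equiv), 0 °C to rt
Reagents that add atoms: none
Why: SN2 C-alkylation of the stabilised phosphonoacetate carbanion with a reactive allylic bromide, a small excess of 12 holding back dialkylation; the new stereocentre is racemic and is destroyed in step 8.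

Step 8
Reactants: 11 4-methoxy-2,5-bis(methoxymethoxy)benzaldehyde; 14 ethyl 2-(diethoxyphosphoryl)-5-methylhex-4-enoate
Product: 15 ethyl (E)-2-{[4-methoxy-2,5-bis(methoxymethoxy)phenyl]methylidene}-5-methylhex-4-enoate (aryl trans to the ester)
Conditions: NaH, THF, 0 °C; then 11, rt to 60 °C
Reagents that add atoms: none
Why: Horner–Wadsworth–Emmons olefination, in which reversible addition and the preference for aryl anti to the ester should give mainly the E-alkene; a minor Z-isomer is harmless because the geometry is lost in step 10.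

Step 9
Reactants: 15 ethyl (E)-2-{[4-methoxy-2,5-bis(methoxymethoxy)phenyl]methylidene}-5-methylhex-4-enoate
Product: 16 (E)-2-{[4-methoxy-2,5-bis(methoxymethoxy)phenyl]methylidene}-5-methylhex-4-enoic acid (the α-prenylcinnamic acid, aryl trans to CO2H)
Conditions: LiOH·H2O, THF/MeOH/H2O, 60 °C; then 1 M HCl to pH 4, 0 °C
Reagents that add atoms: lithium hydroxide, [Li+].[OH-]
Why: Saponification of the ester; MOM acetals are inert to hydroxide and the brief cold acidification is too mild to cleave them.

Step 10
Reactants: 6 3,5-bis(methoxymethoxy)-2-(trimethylsilyl)phenyl trifluoromethanesulfonate; 16 (E)-2-{[4-methoxy-2,5-bis(methoxymethoxy)phenyl]methylidene}-5-methylhex-4-enoic acid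
Product: 19 rac-(2R,3S)-2-[4-methoxy-2,5-bis(methoxymethoxy)phenyl]-5,7-bis(methoxymethoxy)-3-(3-methylbut-2-en-1-yl)chroman-4-one (trans-flavanone tetra-MOM ether), via 3,5-bis(methoxymethoxy)benzyne 17 (not isolated), via 2'-hydroxy-α-prenylchalcone 18 (not isolated)
Conditions: CsF (4 equiv), 6 (1.4 equiv), THF, 125 °C, sealed tube, 24 h
Reagents that add atoms: none
Why: Fluoride attacks silicon and expels triflate to give aryne 17; the carboxylate of 16 adds through oxygen to the aryne carbon remote from the flanking MOM ether, the aryl anion formed beside that ether attacks the ester carbonyl to give a four-membered alkoxide, and its opening delivers the ortho-acyl phenoxide 18, so that O1–C8a and C4–C4a are in place. The closest known reaction type is the fluoride-induced insertion of arynes into the C–O bond of carboxylic acids, which gives ortho-hydroxyaryl ketones and, from α,β-unsaturated acids, chroman-4-ones. Ring C then closes by 6-endo-trig oxa-Michael addition of the phenoxide oxygen to the β-carbon of the enone, forming O1–C2. C2 is set in this reversible addition and C3 by protonation of the enolate; under the basic conditions both should equilibrate to the trans isomer with aryl and prenyl equatorial, as a racemate, and both are erased in step 11. The step needs regioselective addition to the aryne, which the inductive effect and ring distortion of the C5 MOM ether next to the aryne secure. It also needs acyl transfer to outrun protonation of the aryl anion, which the high temperature favours.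

Step 11
Reactants: 19 rac-(2R,3S)-2-[4-methoxy-2,5-bis(methoxymethoxy)phenyl]-5,7-bis(methoxymethoxy)-3-(3-methylbut-2-en-1-yl)chroman-4-one
Product: 20 2-[4-methoxy-2,5-bis(methoxymethoxy)phenyl]-5,7-bis(methoxymethoxy)-3-(3-methylbut-2-en-1-yl)-4H-chromen-4-one
Conditions: DDQ (2.5 equiv), 1,4-dioxane, 100 °C
Reagents that add atoms: none
Why: Quinone dehydrogenation, in which hydride abstraction from C2 (benzylic to the electron-rich ring B and α to O1) and loss of the C3 proton should give the chromone and remove both stereocentres; the MOM ethers keep the hydroquinone ring from being oxidised.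

Step 12
Reactants: 20 2-[4-methoxy-2,5-bis(methoxymethoxy)phenyl]-5,7-bis(methoxymethoxy)-3-(3-methylbut-2-en-1-yl)-4H-chromen-4-one
Product: 21 5,7-dihydroxy-2-(2,5-dihydroxy-4-methoxyphenyl)-3-(3-methylbut-2-en-1-yl)-4H-chromen-4-one (CNP0426236.0)
Conditions: 3 M aq. HCl/MeOH (1:5), 50 °C, Ar
Reagents that add atoms: none
Why: Acid-catalysed acetal solvolysis should remove all four MOM groups as dimethoxymethane under conditions that a trisubstituted prenyl alkene normally survives; argon protects the freed methoxyhydroquinone ring from air oxidation.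

Compound list
1 | phloroglucinol | Oc1cc(O)cc(O)c1 | starting material
2 | 3,5-bis(methoxymethoxy)phenol | COCOc1cc(O)cc(OCOC)c1 | intermediate
3 | 2-bromo-3,5-bis(methoxymethoxy)phenol | Oc1cc(OCOC)cc(OCOC)c1Br | intermediate
4 | [2-bromo-3,5-bis(methoxymethoxy)phenoxy]trimethylsilane | C[Si](C)(C)Oc1cc(OCOC)cc(OCOC)c1Br | intermediate (not isolated)
5 | lithium 3,5-bis(methoxymethoxy)-2-(trimethylsilyl)phenoxide | [Li+].[O-]c1cc(OCOC)cc(OCOC)c1[Si](C)(C)C | intermediate (not isolated)
6 | 3,5-bis(methoxymethoxy)-2-(trimethylsilyl)phenyl trifluoromethanesulfonate | COCOc1cc(OCOC)c([Si](C)(C)C)c(OS(=O)(=O)C(F)(F)F)c1 | intermediate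
7 | 2-methoxyhydroquinone | COc1cc(O)ccc1O | starting material
8 | 2-methoxy-1,4-bis(methoxymethoxy)benzene | COCOc1ccc(OCOC)c(OC)c1 | intermediate
9 | 1-bromo-4-methoxy-2,5-bis(methoxymethoxy)benzene | Brc1cc(OCOC)c(OC)cc1OCOC | intermediate
10 | [4-methoxy-2,5-bis(methoxymethoxy)phenyl]lithium | [Li]c1cc(OCOC)c(OC)cc1OCOC | intermediate (not isolated)
11 | 4-methoxy-2,5-bis(methoxymethoxy)benzaldehyde | O=Cc1cc(OCOC)c(OC)cc1OCOC | intermediate
12 | triethyl phosphonoacetate | CCOC(=O)CP(=O)(OCC)OCC | starting material
13 | prenyl bromide | CC(C)=CCBr | starting material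
14 | ethyl 2-(diethoxyphosphoryl)-5-methylhex-4-enoate (racemic, one enantiomer drawn) | CCOC(=O)[C@H](CC=C(C)C)P(=O)(OCC)OCC | intermediate
15 | ethyl (E)-2-{[4-methoxy-2,5-bis(methoxymethoxy)phenyl]methylidene}-5-methylhex-4-enoate | CC(C)=CC/C(=C\c1cc(OCOC)c(OC)cc1OCOC)C(=O)OCC | intermediate
16 | (E)-2-{[4-methoxy-2,5-bis(methoxymethoxy)phenyl]methylidene}-5-methylhex-4-enoic acid | CC(C)=CC/C(=C\c1cc(OCOC)c(OC)cc1OCOC)C(=O)O | intermediate
17 | 3,5-bis(methoxymethoxy)benzyne | COCOC1=CC(OCOC)=CC#C1 | intermediate (not isolated)
18 | (E)-1-[2-hydroxy-4,6-bis(methoxymethoxy)phenyl]-2-{[4-methoxy-2,5-bis(methoxymethoxy)phenyl]methylidene}-5-methylhex-4-en-1-one (2'-hydroxy-α-prenylchalcone, in the flask as its phenoxide) | CC(C)=CC/C(=C\c1cc(OCOC)c(OC)cc1OCOC)C(=O)c1c(O)cc(OCOC)cc1OCOC | intermediate (not isolated)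
19 | rac-(2R,3S)-2-[4-methoxy-2,5-bis(methoxymethoxy)phenyl]-5,7-bis(methoxymethoxy)-3-(3-methylbut-2-en-1-yl)chroman-4-one (trans) | COCOc1cc(OCOC)c2C(=O)[C@@H](CC=C(C)C)[C@H](c3cc(OCOC)c(OC)cc3OCOC)Oc2c1 | intermediate
20 | 2-[4-methoxy-2,5-bis(methoxymethoxy)phenyl]-5,7-bis(methoxymethoxy)-3-(3-methylbut-2-en-1-yl)-4H-chromen-4-one | COCOc1cc(OCOC)c2c(=O)c(CC=C(C)C)c(-c3cc(OCOC)c(OC)cc3OCOC)oc2c1 | intermediate
21 | 5,7-dihydroxy-2-(2,5-dihydroxy-4-methoxyphenyl)-3-(3-methylbut-2-en-1-yl)-4H-chromen-4-one (CNP0426236.0) | COc1cc(O)c(-c2oc3cc(O)cc(O)c3c(=O)c2CC=C(C)C)cc1O | target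

Total step count: 12.
Longest linear sequence: 8 steps (steps 4, 5, 6, 8, 9, 10, 11, 12, from 2-methoxyhydroquinone).

Steps most likely to fail

1. Step 10. The aryl anion may be protonated before it reaches the carbonyl, which stops the sequence at simple O-arylation. The aryne may also be consumed by an ene reaction with the prenyl alkene, or ring closure may stay incomplete. The fallback generates the same aryl anion by halogen–metal exchange and sets out from 3 and 16. The two are coupled (EDC·HCl, DMAP, CH2Cl2, rt) to the aryl ester 2-bromo-3,5-bis(methoxymethoxy)phenyl (E)-2-{[4-methoxy-2,5-bis(methoxymethoxy)phenyl]methylidene}-5-methylhex-4-enoate F1. Treatment with t-BuLi (2.1 equiv, THF, −100 °C) should effect bromine–lithium exchange and an anionic Fries-type 1,3-O→C acyl shift, giving 18, isolated this time as the phenol after work-up. NaOAc in EtOH at reflux then closes ring C, and the fallback rejoins the route at 19.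

2. Step 11. Hydride abstraction at the allylic methylene of the prenyl chain, or oxidative degradation of the electron-rich ring B, may compete with removal of the C2 and C3 hydrogens. The fallback sets out from 19. Soft enolisation (TMSOTf, Et3N, CH2Cl2, −78 to 0 °C) should give the silyl enol ether rac-{[2-(4-methoxy-2,5-bis(methoxymethoxy)phenyl)-5,7-bis(methoxymethoxy)-3-(3-methylbut-2-en-1-yl)-2H-chromen-4-yl]oxy}trimethylsilane F2. Saegusa–Ito oxidation (Pd(OAc)2, MeCN, rt) converts it into 20, where the route is rejoined.

3. Step 12. Protic acid may hydrate the prenyl alkene or cyclise it onto the freed 2'-hydroxyl, and the liberated hydroquinone may oxidise in air. The fallback sets out from 20 and avoids Brønsted acid and heat. TMSOTf and 2,2'-bipyridyl (MeCN, 0 °C to rt) should exchange each aryl MOM ether for a silyl ether, giving 2-[4-methoxy-2,5-bis(trimethylsilyloxy)phenyl]-5,7-bis(trimethylsilyloxy)-3-(3-methylbut-2-en-1-yl)-4H-chromen-4-one F3. Addition of water hydrolyses the silyl ethers, and the fallback arrives at 21.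

Further compounds
F1 | step 10 | 2-bromo-3,5-bis(methoxymethoxy)phenyl (E)-2-{[4-methoxy-2,5-bis(methoxymethoxy)phenyl]methylidene}-5-methylhex-4-enoate | CC(C)=CC/C(=C\c1cc(OCOC)c(OC)cc1OCOC)C(=O)Oc1cc(OCOC)cc(OCOC)c1Br
F2 | step 11 | rac-{[2-(4-methoxy-2,5-bis(methoxymethoxy)phenyl)-5,7-bis(methoxymethoxy)-3-(3-methylbut-2-en-1-yl)-2H-chromen-4-yl]oxy}trimethylsilane (one enantiomer drawn) | COCOc1cc(OCOC)c2C(O[Si](C)(C)C)=C(CC=C(C)C)[C@H](c3cc(OCOC)c(OC)cc3OCOC)Oc2c1
F3 | step 12 | 2-[4-methoxy-2,5-bis(trimethylsilyloxy)phenyl]-5,7-bis(trimethylsilyloxy)-3-(3-methylbut-2-en-1-yl)-4H-chromen-4-one | COc1cc(O[Si](C)(C)C)c(-c2oc3cc(O[Si](C)(C)C)cc(O[Si](C)(C)C)c3c(=O)c2CC=C(C)C)cc1O[Si](C)(C)C
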